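**Plan**

- Retrosynthetic cuts: the acetate; C13=C16 and C14–C15 (ene–yne metathesis of a C13 alkyne); C9–C11 (coupling at a C9 enol triflate) and O8/H9 (syn hydroboration of C8=C9); C4–C18 (formaldehyde aldol), with the axial C19 methyl traced back to a lactone carbonyl; C2–C3 of ring A (primary C2 radical onto an α-methylene-γ-lactone); C10–C1 and C10–C20 (enolate alkylations of carvone).
- Forward: ring B is (S)-carvone. Its C10 is made quaternary (methyl, then allyl), C6 is hydroxylated, and the isopropenyl methyl (C19) is oxidised and closed onto O6 as a temporary lactone ring. Ring A is then closed by the radical, the lactone is opened and its carbon reduced back to the C4 methyl, and the side chain is completed last.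
- Feature used: O6 on C6 and C4 on C5 are trans-diequatorial on ring B, so O6 can be tied to C19 as a trans-fused γ-lactone. This makes the isopropenyl CH2 (C3) the β-carbon of an acceptor and locks the chair in which C3 lies gauche to C2 of the equatorial two-carbon arm on C10.
- Stereochemistry: C5 is bought with (S)-carvone; C10 and C6 are set anti to the isopropenyl group; C4 by equatorial aldol attack anti to the axial C20; C8 and C9 by hydroboration anti to C20.

Key step: step 9

Remark: atoms are numbered as in the labdane skeleton of the target in all intermediates (ring A C1–C5/C10, ring B C5–C10, side chain C11–C16, C17 on C8, C18 = CH2OAc and C19 = CH3 on C4, C20 on C10).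

**Route**

Step 1
Reactants: 1 (S)-(+)-carvone
Product: 3 C10-methyl enone (6-methylcarvone; C10 epimers), via lithium dienolate 2 (not isolated)
Conditions: LiN(iPr)2 (LDA), THF, −78 °C; MeI, −78 → 0 °C
Reagents that add atoms: iodomethane, CI
Why: Kinetic deprotonation at C10 gives the cross-conjugated dienolate, which is C-methylated (enolate alkylation); the C10 configuration formed here is erased in step 2.

Step 2
Reactants: 3 C10-methyl enone
Product: 5 C10-allyl-C10-methyl enone (allyl trans to isopropenyl), via lithium dienolate 4 (not isolated)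
Conditions: LiN(iPr)2, THF, −78 °C; allyl bromide, DMPU, −78 → 0 °C
Reagents that add atoms: allyl bromide, C=CCBr
Why: Enolate alkylation in which allyl bromide should enter on the face opposite the neighbouring isopropenyl group on C5, so that the two-carbon arm ends trans to C4 and the quaternary centre C10 is set.

Step 3
Reactants: 5 C10-allyl-C10-methyl enone
Product: 6 tert-butyldimethylsilyl dienol ether (C9(OSi)=C8–C7=C6)
Conditions: TBSOTf, Et3N, CH2Cl2, 0 °C → rt
Reagents that add atoms: tert-butyldimethylsilyl triflate, CC(C)(C)[Si](C)(C)OS(=O)(=O)C(F)(F)F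
Why: Soft enolisation; with no hydrogen left on C10 the O-silylated enone can only lose a C6 proton, which gives the linear 2-silyloxy diene.

Step 4
Reactants: 6 silyl dienol ether
Product: 7 6-hydroxy enone (hydroxyl trans to isopropenyl)
Conditions: m-CPBA, NaHCO3, CH2Cl2, −20 → 0 °C; aqueous work-up
Reagents that add atoms: 3-chloroperbenzoic acid, OOC(=O)c1cccc(Cl)c1
Why: Vinylogous Rubottom oxidation in which the peracid should attack the diene terminus C6 on the face opposite the isopropenyl group on C5, giving the trans γ-hydroxy enone and setting C6.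

Step 5
Reactants: 7 6-hydroxy enone
Product: 8 allylic diol (C19 hydroxylated)
Conditions: SeO2 (cat.), t-BuOOH, salicylic acid (cat.), CH2Cl2, rt
Reagents that add atoms: selenium dioxide, O=[Se]=O; tert-butyl hydroperoxide, CC(C)(C)OO
Why: Riley allylic oxidation (ene reaction, then 2,3-sigmatropic shift) at the methyl group of the most electron-rich alkene, the 1,1-disubstituted isopropenyl group, while the monosubstituted allyl group and the enone should react far more slowly.

Step 6
Reactants: 8 allylic diol
Product: 11 α-methylene-γ-lactone (trans-fused on C5–C6), via hydroxy enal 9 (not isolated), via lactol 10 (not isolated)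
Conditions: TEMPO (cat.), PhI(OAc)2, CH2Cl2, rt
Reagents that add atoms: none
Why: Oxoammonium oxidation of the primary allylic alcohol, closure of the enal onto the trans-vicinal O6 and oxidation of the lactol give the lactone, the primary alcohol being oxidised faster than the secondary one.

Step 7
Reactants: 11 α-methylene lactone
Product: 14 C2 alcohol, via ozonide 12 (not isolated), via aldehyde 13 (not isolated)
Conditions: O3, CH2Cl2, −78 °C (Sudan Red 7B as end-point indicator); PPh3, −78 °C → rt; NaBH(OAc)3, AcOH, rt
Reagents that add atoms: ozone, [O-][O+]=O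
Why: Ozonolysis with reductive work-up, in which the isolated allyl double bond should be consumed well before the two electron-poor conjugated alkenes and the triacetoxyborohydride reduces only the aldehyde.

Step 8
Reactants: 14 C2 alcohol
Product: 15 C2 iodide
Conditions: I2, PPh3, imidazole, CH2Cl2, 0 °C
Reagents that add atoms: iodine, II
Why: Appel reaction of the unhindered primary alcohol, fast at 0 °C and mild enough to spare the α-methylene lactone.

Step 9
Reactants: 15 C2 iodide
Product: 16 tricyclic lactone enone (rings A and B trans-fused; C4–H)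
Conditions: (Me3Si)3SiH, AIBN, PhH (0.01 M), 80 °C, slow addition of the silane
Reagents that add atoms: none
Why: The silyl radical abstracts iodine from C2, the primary C2 radical adds to C3 (the unsubstituted terminus of the α-methylene lactone), and the α-acyl radical at C4 takes a hydrogen atom from the silane, which carries the chain. The closest known reaction type is the Giese-type cyclisation of ω-iodoalkyl radicals onto 2-substituted acrylates. Ring A closes in the 6-endo-trig mode, because the 5-exo alternative would have to attack the fully substituted C4 and leave an unstabilised primary radical. No stereocentre of the target is created: the trans ring fusion follows from the trans-diequatorial arm on C10 and C4 on C5 on the chair of ring B that the trans-fused lactone locks, and the C4–H centre formed here (either epimer serves) is erased in step 13. The step needs cyclisation to beat direct reduction of the C2 radical, which high dilution and slow silane addition against a fast addition to an activated alkene should secure, and it needs the enone to stay untouched, which holds because C7 is transannular to the equatorial arm.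

Step 10
Reactants: 16 tricyclic lactone enone
Product: 18 C9 enol triflate (C8=C9), via lithium enolate 17 (not isolated)
Conditions: Li[HB(sBu)3] (L-Selectride), THF, −78 °C; PhNTf2, −78 → 0 °C
Reagents that add atoms: N-phenylbis(trifluoromethanesulfonimide), O=S(=O)(N(c1ccccc1)S(=O)(=O)C(F)(F)F)C(F)(F)F
Why: Conjugate reduction by the hindered borohydride (1,2-attack is blocked by quaternary C10 and the α-methyl group) gives the C8=C9 enolate regiospecifically, which is trapped on oxygen as the triflate while the lactone survives at −78 °C.

Step 11
Reactants: 18 C9 enol triflate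
Product: 19 dioxolane lactone (C9–C11 bond formed)
Conditions: BrZnCH2CH2CH(OCH2CH2O) ([2-(1,3-dioxolan-2-yl)ethyl]zinc bromide), Pd(OAc)2 (cat.), SPhos (cat.), THF/NMP, 60 °C
Reagents that add atoms: [2-(1,3-dioxolan-2-yl)ethyl]zinc bromide, Br[Zn]CCC1OCCO1
Why: Negishi coupling of an alkylzinc halide with the enol triflate under neutral conditions that leave the lactone intact, the bulky biaryl phosphine favouring reductive elimination over β-hydride elimination.

Step 12
Reactants: 19 dioxolane lactone
Product: 20 dioxolane lactol
Conditions: iBu2AlH, CH2Cl2, −78 °C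
Reagents that add atoms: none
Why: Partial reduction of the lactone stops at the tetrahedral aluminate at low temperature and gives the lactol on work-up.

Step 13
Reactants: 20 dioxolane lactol
Product: 21 hydroxymethyl aldehyde (C18 equatorial; C19 formyl axial)
Conditions: aq. CH2O, K2CO3, MeOH/THF, rt
Reagents that add atoms: formaldehyde, C=O
Why: Crossed aldol reaction under kinetic control, in which the lactol opens to the C4 aldehyde and its enolate adds formaldehyde on the equatorial face opposite the axial C20 methyl, so that the hydroxymethyl group (C18) ends equatorial next to O6 and C4 is set.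

Step 14
Reactants: 21 hydroxymethyl aldehyde
Product: 23 4-methyl-6,18-diol, via tosylhydrazone 22 (not isolated)
Conditions: TsNHNH2, EtOH, 50 °C; catecholborane, CHCl3, 0 °C → rt; NaOAc·3H2O, 60 °C
Reagents that add atoms: none
Why: Mild Wolff–Kishner-type deoxygenation through the tosylhydrazone turns the axial formyl group into the C19 methyl under conditions that avoid retro-aldol loss of C18 and leave the alkene and the acetal alone.

Step 15
Reactants: 23 4-methyl-6,18-diol
Product: 26 hydroxy aldehyde (in equilibrium with its six-membered lactol on O8), via C8 alkylborane 24 (not isolated), via dioxolane triol 25 (not isolated)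
Conditions: BH3·THF (excess), THF, 0 → 40 °C; NaOH, H2O2, 0 °C → rt; 2 M HCl, THF, rt
Reagents that add atoms: hydrogen peroxide, OO; water, O
Why: Hydroboration–oxidation in which borane should add syn to the C8=C9 bond from the face opposite the axial C20 with boron on C8 (the carbon remote from quaternary C10), and oxidation with retention gives the equatorial tertiary alcohol and H9 on the same face, setting C8 and C9, before aqueous acid unmasks the aldehyde.

Step 16
Reactants: 26 hydroxy aldehyde
Product: 27 alkyne triol
Conditions: dimethyl (1-diazo-2-oxopropyl)phosphonate, K2CO3, MeOH, 0 °C → rt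
Reagents that add atoms: dimethyl (1-diazo-2-oxopropyl)phosphonate, COP(=O)(OC)C(=[N+]=[N-])C(C)=O
Why: Seyferth–Gilbert homologation with the Ohira–Bestmann reagent, which reacts with the open aldehyde form under mildly basic conditions that the free alcohols tolerate.

Step 17
Reactants: 27 alkyne triol
Product: 28 diene triol
Conditions: ethylene (1 atm), second-generation Grubbs catalyst (H2IMes)(PCy3)Cl2Ru=CHPh (cat.), CH2Cl2, 40 °C
Reagents that add atoms: ethylene, C=C
Why: Cross ene–yne metathesis of the terminal alkyne with ethylene gives the 2-substituted buta-1,3-diene directly and tolerates free hydroxyl groups.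

Step 18
Reactants: 28 diene triol
Product: 29 target compound
Conditions: Ac2O (1.1 equiv), pyridine, CH2Cl2, 0 °C
Reagents that add atoms: acetic anhydride, CC(=O)OC(C)=O
Why: Selective acylation, the primary C18 hydroxyl reacting much faster than the hindered secondary hydroxyl on C6 and the tertiary one on C8.

**Compound list**

1 | (S)-(+)-carvone | O=C1C(C)=CC[C@H](C(C)=C)C1 | starting material
2 | lithium dienolate of 1 | [Li]OC1=C[C@@H](C(C)=C)CC=C1C | intermediate
3 | C10-methyl enone (6-methylcarvone; C10 epimers) | O=C1C(C)=CC[C@H](C(C)=C)C1C | intermediate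
4 | lithium dienolate of 3 | [Li]OC1=C(C)[C@@H](C(C)=C)CC=C1C | intermediate
5 | C10-allyl-C10-methyl enone (allyl trans to isopropenyl) | O=C1C(C)=CC[C@H](C(C)=C)[C@@]1(C)CC=C | intermediate
6 | tert-butyldimethylsilyl dienol ether | CC(C)(C)[Si](C)(C)OC1=C(C)C=C[C@H](C(C)=C)[C@@]1(C)CC=C | intermediate
7 | 6-hydroxy enone (hydroxyl trans to isopropenyl) | O=C1C(C)=C[C@@H](O)[C@H](C(C)=C)[C@@]1(C)CC=C | intermediate
8 | allylic diol | O=C1C(C)=C[C@@H](O)[C@H](C(=C)CO)[C@@]1(C)CC=C | intermediate
9 | hydroxy enal | O=C1C(C)=C[C@@H](O)[C@H](C(=C)C=O)[C@@]1(C)CC=C | intermediate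
10 | lactol (anomers) | O=C1C(C)=C[C@H]2OC(O)C(=C)[C@@H]2[C@@]1(C)CC=C | intermediate
11 | α-methylene-γ-lactone | O=C1C(C)=C[C@H]2OC(=O)C(=C)[C@@H]2[C@@]1(C)CC=C | intermediate
12 | ozonide | O=C1C(C)=C[C@H]2OC(=O)C(=C)[C@@H]2[C@@]1(C)CC3OCOO3 | intermediate
13 | C2 aldehyde | O=C1C(C)=C[C@H]2OC(=O)C(=C)[C@@H]2[C@@]1(C)CC=O | intermediate
14 | C2 alcohol | O=C1C(C)=C[C@H]2OC(=O)C(=C)[C@@H]2[C@@]1(C)CCO | intermediate
15 | C2 iodide | O=C1C(C)=C[C@H]2OC(=O)C(=C)[C@@H]2[C@@]1(C)CCI | intermediate
16 | tricyclic lactone enone (drawn as the all-chair C4 epimer) | O=C1C(C)=C[C@H]2OC(=O)[C@H]3CCC[C@]1(C)[C@H]23 | intermediate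
17 | lithium enolate | [Li]OC1=C(C)C[C@H]2OC(=O)[C@H]3CCC[C@]1(C)[C@H]23 | intermediate
18 | C9 enol triflate | O=S(=O)(OC1=C(C)C[C@H]2OC(=O)[C@H]3CCC[C@]1(C)[C@H]23)C(F)(F)F | intermediate
19 | dioxolane lactone | C1COC(CCC2=C(C)C[C@H]3OC(=O)[C@H]4CCC[C@]2(C)[C@H]34)O1 | intermediate
20 | dioxolane lactol (anomers) | C1COC(CCC2=C(C)C[C@H]3OC(O)[C@H]4CCC[C@]2(C)[C@H]34)O1 | intermediate
21 | hydroxymethyl aldehyde | C1COC(CCC2=C(C)C[C@@H](O)[C@@H]3[C@@](C=O)(CO)CCC[C@@]23C)O1 | intermediate
22 | tosylhydrazone | C1COC(CCC2=C(C)C[C@@H](O)[C@@H]3[C@@](C=NNS(=O)(=O)c4ccc(C)cc4)(CO)CCC[C@@]23C)O1 | intermediate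
23 | 4-methyl-6,18-diol | C1COC(CCC2=C(C)C[C@@H](O)[C@@H]3[C@@](C)(CO)CCC[C@@]23C)O1 | intermediate
24 | C8 alkylborane (drawn as RBH2; the hydroxyls are borylated in the flask) | C1COC(CC[C@H]2[C@]3(C)CCC[C@](C)(CO)[C@H]3[C@H](O)C[C@]2(C)B)O1 | intermediate
25 | dioxolane triol | C1COC(CC[C@H]2[C@]3(C)CCC[C@](C)(CO)[C@H]3[C@H](O)C[C@]2(C)O)O1 | intermediate
26 | hydroxy aldehyde (open form) | O=CCC[C@H]1[C@]2(C)CCC[C@](C)(CO)[C@H]2[C@H](O)C[C@]1(C)O | intermediate
27 | alkyne triol | C#CCC[C@H]1[C@]2(C)CCC[C@](C)(CO)[C@H]2[C@H](O)C[C@]1(C)O | intermediate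
28 | diene triol | C=CC(=C)CC[C@H]1[C@]2(C)CCC[C@](C)(CO)[C@H]2[C@H](O)C[C@]1(C)O | intermediate
29 | target compound | C=CC(=C)CC[C@H]1[C@]2(C)CCC[C@](C)(COC(C)=O)[C@H]2[C@H](O)C[C@]1(C)O | target

**Step count**

Total: 18 steps. Longest linear sequence: 18 steps, all from (S)-carvone.

**Steps most likely to fail**

Step 15. The borane may add only slowly to the shielded tetrasubstituted C8=C9 bond, or place boron on C9, or approach from the C20 face.

Step 11. Oxidative addition and transmetalation at the tetrasubstituted triflate next to quaternary C10 may be slow, so that β-hydride elimination or protodemetalation of the alkyl partner takes over. The fallback sets out from 16 and uses carbonyl addition in place of cross-coupling. Conjugate reduction (Li[HB(sBu)3], THF, −78 °C, then NH4Cl) would give the saturated ketone F3. Addition of [2-(1,3-dioxolan-2-yl)ethyl]magnesium bromide with CeCl3 (THF, −78 °C) would give the tertiary alcohol F4. Dehydration towards C8 (SOCl2, pyridine, 0 °C) would come back to the route at 19.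

Step 4. The peracid may attack the diene on the face of the isopropenyl group, or at the enol-ether carbon C8 instead of C6. The fallback for the facial problem sets out from 6, accepts the wrong face and inverts afterwards. The oxidation would then give the cis-hydroxy enone F1. A Mitsunobu reaction (4-nitrobenzoic acid, PPh3, DIAD, THF) would give the inverted 4-nitrobenzoate F2, and methanolysis (K2CO3, MeOH) would come back to the route at 7.

**Further compounds**

F1 | step 4 | cis-hydroxy enone (C6 epimer of 7) | O=C1C(C)=C[C@H](O)[C@H](C(C)=C)[C@@]1(C)CC=C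
F2 | step 4 | 4-nitrobenzoate of 7 | O=C1C(C)=C[C@@H](OC(=O)c2ccc(cc2)[N+](=O)[O-])[C@H](C(C)=C)[C@@]1(C)CC=C
F3 | step 11 | saturated C9 ketone (C8 epimers) | O=C1C(C)C[C@H]2OC(=O)[C@H]3CCC[C@]1(C)[C@H]23
F4 | step 11 | tertiary C9 alcohol | OC1(CCC2OCCO2)C(C)C[C@H]3OC(=O)[C@H]4CCC[C@]1(C)[C@H]34
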